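I began from a one-step world, substrate plus reagent to product, in which scavenger has no term.

all flasks: substrate 0.80 M; initiator 16 mM
- south: reagent 1.2 M; scavenger 1.8 M; run made earlier
- blue: reagent 1.20 M; scavenger 2.40 M; time 10 d
- teal: reagent 1.20 M; scavenger 1.20 M; time 10 d

south run (percent of the substrate charged)

| time / d | substrate / % | product / % |
|---|---|---|
| 0.625 | 72 | 26 |
| 1.25 | 59 | 42 |
| 2.00 | 45 | 54 |
| 3.00 | 31 | 68 |
| 4.00 | 23 | 76 |
| 5.00 | 19 | 78 |

(scatter of a reading: 1.5 percentage points)

- in percentages every species weighs as the substrate in it: one ended chains counts as two
- for released group the idle adduct is counted in
- the earlier runs were read with a standard deviation of 1.5 percentage points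
- candidate steps: reagent + released group <-> idle adduct; scavenger + released group -> scavenged by-product; substrate + initiating radical -> capped initiator + first chain carrier; reagent + first chain carrier <-> product + second chain carrier; substrate + second chain carrier -> released group + first chain carrier; 2 first chain carrier -> ended chains; initiator -> 2 initiating radical
- no earlier run changes the charge of scavenger; that part of a forecast is a guess

- part of the substrate that has reacted at the end, blue
- part of the substrate that has reacted at the end, teal
- what raising the concentration of scavenger from its lowest to its highest value here does to the part of the substrate that has reacted (changes below 5 percentage points count as none) (it falls / no change / it rises)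

1. In that world I continued the south run: between 3.00 d and 5.00 d its substrate readings fell from 31% to 19%, a first-order constant of about 0.245 d⁻¹ as read. At that pace I reckoned 94.4% reacted at 10 d, and I gave blue and teal the same figure.

2. Then I turned the question round: what had to be true for scavenger to move the outcome? I divided the rate of scavenger use by the rate of substrate use, and time dropped out. Each turn of the chain frees one released group and each captured one takes one scavenger, so I took the ratio as one. The fraction of its own charge that scavenger spends is therefore the fraction of substrate reacted divided by the charge of scavenger over the charge of substrate. In teal that charge ratio was 1.50, the cover, and in blue it was 3.00.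

3. For scavenger to run short, the spend had to reach its whole charge. Yet full conversion in teal takes 66.7% of it, and substrate was the limiting reagent. A second route stayed open, reagent held as idle adduct, and the south columns do not show its size. I still committed to no change.

4. The forecast differed from me: 91% for blue, 82% for teal, and it rises, since “more scavenger should keep free reagent higher and the chain faster”.

5. The flasks gave 92.4% in blue and 92.4% in teal, so the trend was no change, a change of 0.045 percentage points.

    reagent + released group ⇌ idle adduct, settled at all times (K = 0.380 M⁻¹)
    scavenger + released group → scavenged by-product (k = 0.300 M⁻¹ h⁻¹)
    substrate + initiating radical → capped initiator + first chain carrier (k = 11000 M⁻¹ s⁻¹)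
    reagent + first chain carrier ⇌ product + second chain carrier (K = 0.440, k = 1.40 × 10⁶ M⁻¹ h⁻¹)
    substrate + second chain carrier → released group + first chain carrier (k = 2.90 × 10⁶ M⁻¹ h⁻¹)
    2 first chain carrier → ended chains (k = 8.30 × 10⁷ M⁻¹ s⁻¹)
    initiator → 2 initiating radical (k = 0.00230 h⁻¹)

In blue at 1.38 d, free released group had a half-life of 1.1 h against scavenger, far shorter than the 1.9 d of substrate in the step that releases it. Teal ended with 0.0447% of its reagent charge as idle adduct, against 40% unbound. By the cover, teal should have kept 38.4% of its scavenger and it held 40%, while blue should have kept 69.2% and it held 70%.

The readings stem from a simulated flask from invented constants; noise was put on by code.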